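The cyclohexane is numbered C1 (quaternary), C2 (methylidene-bearing), C3 (CH(CH3)), then C4–C6. The ring is closed last at the methylene–methylene bond C4–C5. This exploits two features: C3 with C4 maps onto methyl (R)-3-hydroxy-2-methylpropanoate, and a quaternary C1 carrying a vinyl group (C6=C5) is exactly what an SN2′ allylic substitution delivers. A copper-catalysed enantioselective allylic substitution therefore joins an alkenylaluminium (C2–C4) and an allylic phosphate at the C1–C2 bond. The key step then, in one pot, hydroborates the vinyl group and couples the primary borane (C5) with the primary bromide (C4) under palladium catalysis. The precursor is an open-chain bromo-triene; no stereocentre is formed or endangered on ring closure.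

Key step: step 11

Remarks on the chemistry:
- Compounds 1, 6, 10 and 22 are taken as commercial.
- L* in step 8 is one antipode of 1-(2,6-diethylphenyl)-4,5-diphenyl-3-(2-sulfonatophenyl)-4,5-dihydro-1H-imidazol-3-ium (inner salt), the precursor of a bidentate sulfonate N-heterocyclic carbene. The antipode is assumed to be assigned on a model allylic phosphate so that C1 forms with the configuration drawn.
- In the acyclic intermediates the CIP descriptors differ from those of the ring, but the spatial arrangement is the one drawn in the SMILES throughout.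

**Step 1**
Reactants: 1 hexa-1,5-diyne
Product: 4 (2E,6E)-3,6-dimethylocta-2,6-diene-1,8-diol, via bis-alkenylalane 2 (not isolated), via dilithium bis-alanate 3 (not isolated)
Conditions: AlMe3, Cp2ZrCl2 (20 mol %), CH2Cl2, 0 °C → rt; volatiles removed; n-BuLi, THF, −78 °C; (CH2O)n, −78 °C → rt; aqueous work-up
Reagents that add atoms: trimethylaluminium, C[Al](C)C; paraformaldehyde (as formaldehyde), C=O
Why: Zirconium-catalysed methylalumination (Negishi carboalumination) adds CH3 and Al syn across each terminal alkyne with CH3 on the internal carbon, so both trisubstituted alkenes should be born E, and the alanate is hydroxymethylated with retention.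

**Step 2**
Reactants: 4 (2E,6E)-3,6-dimethylocta-2,6-diene-1,8-diol
Product: 5 (2E,6E)-1,8-dibromo-3,6-dimethylocta-2,6-diene
Conditions: PBr3, Et2O, −10 → 0 °C
Reagents that add atoms: phosphorus tribromide, BrP(Br)Br
Why: SN2 bromination of primary allylic alcohols with PBr3 at low temperature should proceed without allylic transposition or loss of alkene geometry.

**Step 3**
Reactants: 5 (2E,6E)-1,8-dibromo-3,6-dimethylocta-2,6-diene; 6 1,2,4,5-tetramethoxybenzene
Product: 8 3-[(2E,6E)-8-bromo-3,6-dimethylocta-2,6-dien-1-yl]-1,2,4,5-tetramethoxybenzene, via aryllithium 7 (not isolated)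
Conditions: 6, n-BuLi, THF, 0 °C; cannulated into 5 (3 equiv), THF, −78 → 0 °C; excess 5 recovered
Reagents that add atoms: none
Why: Directed ortho-lithiation between two methoxy groups followed by SN2 alkylation at one terminus of the excess C2-symmetric bis-allylic bromide (statistical mono-substitution) should give the mono-arylated bromide.

**Step 4**
Reactants: 8 3-[(2E,6E)-8-bromo-3,6-dimethylocta-2,6-dien-1-yl]-1,2,4,5-tetramethoxybenzene
Product: 9 diethyl (2E,6E)-3,6-dimethyl-8-(2,3,5,6-tetramethoxyphenyl)octa-2,6-dien-1-yl phosphate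
Conditions: (EtO)2P(O)OH, Cs2CO3, DMF, rt
Reagents that add atoms: diethyl hydrogen phosphate, CCOP(=O)(O)OCC
Why: O-alkylation of caesium diethyl phosphate by the primary allylic bromide (SN2) should give the allylic phosphate directly, the γ,γ-disubstituted terminus disfavouring SN2′.

**Step 5**
Reactants: 10 methyl (R)-3-hydroxy-2-methylpropanoate
Product: 11 methyl (R)-3-[(tert-butyldimethylsilyl)oxy]-2-methylpropanoate
Conditions: TBSCl, imidazole, CH2Cl2, rt
Reagents that add atoms: tert-butyldimethylsilyl chloride, CC(C)(C)[Si](C)(C)Cl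
Why: Standard silylation of a primary alcohol, which leaves the α-stereocentre untouched.

**Step 6**
Reactants: 11 methyl (R)-3-[(tert-butyldimethylsilyl)oxy]-2-methylpropanoate
Product: 12 (R)-3-[(tert-butyldimethylsilyl)oxy]-2-methylpropanal
Conditions: i-Bu2AlH (1.05 equiv), CH2Cl2, −78 °C; Rochelle salt work-up
Reagents that add atoms: none
Why: Partial reduction of the ester stops at the tetrahedral aluminium hemiacetal at −78 °C, and the aldehyde is used at once to avoid α-epimerisation.

**Step 7**
Reactants: 12 (R)-3-[(tert-butyldimethylsilyl)oxy]-2-methylpropanal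
Product: 13 (S)-tert-butyldimethyl[(2-methylbut-3-yn-1-yl)oxy]silane
Conditions: dimethyl (1-diazo-2-oxopropyl)phosphonate, K2CO3, MeOH, 0 °C → rt
Reagents that add atoms: dimethyl (1-diazo-2-oxopropyl)phosphonate, CC(=O)C(=[N+]=[N-])P(=O)(OC)OC
Why: Ohira–Bestmann (Seyferth–Gilbert) homologation converts the aldehyde into the terminal alkyne under mild carbonate conditions, which should leave the stereocentre intact.

**Step 8**
Reactants: 13 (S)-tert-butyldimethyl[(2-methylbut-3-yn-1-yl)oxy]silane; 9 diethyl (2E,6E)-3,6-dimethyl-8-(2,3,5,6-tetramethoxyphenyl)octa-2,6-dien-1-yl phosphate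
Product: 15 tert-butyl{[(2S,4S,7E)-4-ethenyl-2,4,7-trimethyl-3-methylidene-9-(2,3,5,6-tetramethoxyphenyl)non-7-en-1-yl]oxy}dimethylsilane, via alkenylalane 14 (not isolated)
Conditions: 13 (1.6 equiv), i-Bu2AlH (1.5 equiv), NiCl2(dppp) (3 mol %), THF, 4 °C; then 9, CuCl2·2H2O (5 mol %), L* (6 mol %), THF, −15 °C
Reagents that add atoms: none
Why: Nickel-catalysed α-selective hydroalumination gives the 2-aluminio-1-alkene, which an NHC–copper catalyst should transfer SN2′-selectively to the γ-carbon of the E-allylic phosphate (enantioselective allylic substitution), the chiral ligand setting the quaternary C1 with its vinyl group under catalyst control while C3 is a spectator.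

**Step 9**
Reactants: 15 tert-butyl{[(2S,4S,7E)-4-ethenyl-2,4,7-trimethyl-3-methylidene-9-(2,3,5,6-tetramethoxyphenyl)non-7-en-1-yl]oxy}dimethylsilane
Product: 16 (2S,4S,7E)-4-ethenyl-2,4,7-trimethyl-3-methylidene-9-(2,3,5,6-tetramethoxyphenyl)non-7-en-1-ol
Conditions: Bu4NF, THF, rt
Reagents that add atoms: none
Why: Fluoride-mediated desilylation of a primary silyl ether; nothing else in the molecule is fluoride-sensitive.

**Step 10**
Reactants: 16 (2S,4S,7E)-4-ethenyl-2,4,7-trimethyl-3-methylidene-9-(2,3,5,6-tetramethoxyphenyl)non-7-en-1-ol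
Product: 17 (2S,4S,7E)-1-bromo-4-ethenyl-2,4,7-trimethyl-3-methylidene-9-(2,3,5,6-tetramethoxyphenyl)non-7-ene
Conditions: CBr4, PPh3, CH2Cl2, 0 °C
Reagents that add atoms: carbon tetrabromide, BrC(Br)(Br)Br
Why: Appel bromination of the primary alcohol under neutral conditions should spare the alkenes and the electron-rich arene.

**Step 11**
Reactants: 17 (2S,4S,7E)-1-bromo-4-ethenyl-2,4,7-trimethyl-3-methylidene-9-(2,3,5,6-tetramethoxyphenyl)non-7-ene
Product: 19 3-{(2E)-5-[(1R,3R)-1,3-dimethyl-2-methylidenecyclohexyl]-3-methylpent-2-en-1-yl}-1,2,4,5-tetramethoxybenzene, via alkylborane 18 (not isolated)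
Conditions: 9-BBN dimer (1.1 equiv B–H), THF, 0 °C → rt; then diluted to 0.01 M, Pd(OAc)2 (5 mol %), PCy3 (10 mol %), K3PO4·H2O, THF, rt → 40 °C
Reagents that add atoms: none
Why: Anti-Markovnikov hydroboration puts boron on C5 of the vinyl group; the hydroxide-activated B-alkyl-9-BBN then enters a palladium cycle of SN2-type oxidative addition of zerovalent palladium into the C4–Br bond, intramolecular transmetalation to a seven-membered dialkylpalladacycle and C(sp3)–C(sp3) reductive elimination that forms C4–C5. The closest known reaction type is the Pd/PCy3-catalysed Suzuki–Miyaura coupling of primary alkyl bromides bearing β-hydrogens with B-alkyl-9-BBN reagents, together with B-alkyl Suzuki–Miyaura cyclisations. The cyclohexane is closed by reductive elimination from the palladacycle, formally a 6-exo-tet alkylation of C4 by C5. No stereocentre is created: C1 and C3 are spectators, and C3, allylic but not α to a carbonyl, cannot epimerise. The step needs chemoselective hydroboration of the vinyl group, which sterics should secure (the C2 alkene is flanked by quaternary C1 and tertiary C3, the side-chain alkene is trisubstituted), and ring closure ahead of oligomerisation and β-hydride elimination, which high dilution, the gem-disubstituted C1 and the bulky electron-rich PCy3 should secure.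

**Step 12**
Reactants: 19 3-{(2E)-5-[(1R,3R)-1,3-dimethyl-2-methylidenecyclohexyl]-3-methylpent-2-en-1-yl}-1,2,4,5-tetramethoxybenzene
Product: 20 2,5-dimethoxy-3-{(2E)-5-[(1R,3R)-1,3-dimethyl-2-methylidenecyclohexyl]-3-methylpent-2-en-1-yl}cyclohexa-2,5-diene-1,4-dione
Conditions: (NH4)2Ce(NO3)6 (2.5 equiv), MeCN/H2O, 0 °C
Reagents that add atoms: water, O
Why: Oxidative demethylation of a para-dimethoxy pair by ceric ammonium nitrate gives the p-quinone (both para pairs lead to the same 2,5-dimethoxy-3-alkyl quinone), and short exposure at 0 °C should spare the alkenes.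

**Step 13**
Reactants: 20 2,5-dimethoxy-3-{(2E)-5-[(1R,3R)-1,3-dimethyl-2-methylidenecyclohexyl]-3-methylpent-2-en-1-yl}cyclohexa-2,5-diene-1,4-dione
Product: 21 2-hydroxy-5-methoxy-3-{(2E)-5-[(1R,3R)-1,3-dimethyl-2-methylidenecyclohexyl]-3-methylpent-2-en-1-yl}cyclohexa-2,5-diene-1,4-dione
Conditions: KOH, MeOH/H2O, rt; then 1 M HCl
Reagents that add atoms: potassium hydroxide, [K+].[OH-]
Why: Addition–elimination hydrolysis of the vinylogous methyl ester next to the alkyl chain (twisted out of conjugation and so the more electrophilic) should give the hydroxyquinone, whose vinylogous carboxylate stops further hydrolysis.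

**Step 14**
Reactants: 21 2-hydroxy-5-methoxy-3-{(2E)-5-[(1R,3R)-1,3-dimethyl-2-methylidenecyclohexyl]-3-methylpent-2-en-1-yl}cyclohexa-2,5-diene-1,4-dione; 22 3-methylbutan-1-amine
Product: 23 metachromin H
Conditions: 22 (3 equiv), EtOH, rt; dilute acid wash
Reagents that add atoms: none
Why: Addition–elimination (vinylogous transamidation) of the primary amine at the remaining methoxy-bearing carbon C5 should give the aminoquinone, the C2 oxygen being deactivated as its enolate.

**Compound list**
1 | hexa-1,5-diyne | C#CCCC#C | starting material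
2 | (1E,5E)-1,6-bis(dimethylalumanyl)-2,5-dimethylhexa-1,5-diene | C[Al](C)/C=C(C)/CC/C(C)=C/[Al](C)C | intermediate
3 | dilithium bis-alanate of 2 (one n-butyl added to each aluminium) | [Li+].[Li+].CCCC[Al-](C)(C)/C=C(C)/CC/C(C)=C/[Al-](C)(C)CCCC | intermediate
4 | (2E,6E)-3,6-dimethylocta-2,6-diene-1,8-diol | OC/C=C(C)/CC/C(C)=C/CO | intermediate
5 | (2E,6E)-1,8-dibromo-3,6-dimethylocta-2,6-diene | BrC/C=C(C)/CC/C(C)=C/CBr | intermediate
6 | 1,2,4,5-tetramethoxybenzene | COc1cc(OC)c(OC)cc1OC | starting material
7 | (2,3,5,6-tetramethoxyphenyl)lithium | [Li]c1c(OC)c(OC)cc(OC)c1OC | intermediate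
8 | 3-[(2E,6E)-8-bromo-3,6-dimethylocta-2,6-dien-1-yl]-1,2,4,5-tetramethoxybenzene | BrC/C=C(C)/CC/C(C)=C/Cc1c(OC)c(OC)cc(OC)c1OC | intermediate
9 | diethyl (2E,6E)-3,6-dimethyl-8-(2,3,5,6-tetramethoxyphenyl)octa-2,6-dien-1-yl phosphate | CCOP(=O)(OCC)OC/C=C(C)/CC/C(C)=C/Cc1c(OC)c(OC)cc(OC)c1OC | intermediate
10 | methyl (R)-3-hydroxy-2-methylpropanoate | COC(=O)[C@H](C)CO | starting material
11 | methyl (R)-3-[(tert-butyldimethylsilyl)oxy]-2-methylpropanoate | COC(=O)[C@H](C)CO[Si](C)(C)C(C)(C)C | intermediate
12 | (R)-3-[(tert-butyldimethylsilyl)oxy]-2-methylpropanal | O=C[C@H](C)CO[Si](C)(C)C(C)(C)C | intermediate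
13 | (S)-tert-butyldimethyl[(2-methylbut-3-yn-1-yl)oxy]silane | C#C[C@H](C)CO[Si](C)(C)C(C)(C)C | intermediate
14 | diisobutyl[(3R)-4-(tert-butyldimethylsilyloxy)-3-methylbut-1-en-2-yl]aluminium (same spatial arrangement as 13) | C=C([Al](CC(C)C)CC(C)C)[C@H](C)CO[Si](C)(C)C(C)(C)C | intermediate
15 | tert-butyl{[(2S,4S,7E)-4-ethenyl-2,4,7-trimethyl-3-methylidene-9-(2,3,5,6-tetramethoxyphenyl)non-7-en-1-yl]oxy}dimethylsilane | C=C[C@](C(=C)[C@H](C)CO[Si](C)(C)C(C)(C)C)(C)CC/C(C)=C/Cc1c(OC)c(OC)cc(OC)c1OC | intermediate
16 | (2S,4S,7E)-4-ethenyl-2,4,7-trimethyl-3-methylidene-9-(2,3,5,6-tetramethoxyphenyl)non-7-en-1-ol | C=C[C@](C(=C)[C@H](C)CO)(C)CC/C(C)=C/Cc1c(OC)c(OC)cc(OC)c1OC | intermediate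
17 | (2S,4S,7E)-1-bromo-4-ethenyl-2,4,7-trimethyl-3-methylidene-9-(2,3,5,6-tetramethoxyphenyl)non-7-ene | C=C[C@](C(=C)[C@H](C)CBr)(C)CC/C(C)=C/Cc1c(OC)c(OC)cc(OC)c1OC | intermediate
18 | B-alkyl-9-borabicyclo[3.3.1]nonane from anti-Markovnikov hydroboration of the ethenyl group of 17 (stereocentres unchanged) | B1(CC[C@](C(=C)[C@H](C)CBr)(C)CC/C(C)=C/Cc3c(OC)c(OC)cc(OC)c3OC)C2CCCC1CCC2 | intermediate
19 | 3-{(2E)-5-[(1R,3R)-1,3-dimethyl-2-methylidenecyclohexyl]-3-methylpent-2-en-1-yl}-1,2,4,5-tetramethoxybenzene | C=C1[C@H](C)CCC[C@]1(C)CC/C(C)=C/Cc1c(OC)c(OC)cc(OC)c1OC | intermediate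
20 | 2,5-dimethoxy-3-{(2E)-5-[(1R,3R)-1,3-dimethyl-2-methylidenecyclohexyl]-3-methylpent-2-en-1-yl}cyclohexa-2,5-diene-1,4-dione | C=C1[C@H](C)CCC[C@]1(C)CC/C(C)=C/CC1=C(OC)C(=O)C=C(OC)C1=O | intermediate
21 | 2-hydroxy-5-methoxy-3-{(2E)-5-[(1R,3R)-1,3-dimethyl-2-methylidenecyclohexyl]-3-methylpent-2-en-1-yl}cyclohexa-2,5-diene-1,4-dione | C=C1[C@H](C)CCC[C@]1(C)CC/C(C)=C/CC1=C(O)C(=O)C=C(OC)C1=O | intermediate
22 | 3-methylbutan-1-amine | CC(C)CCN | starting material
23 | metachromin H, 2-hydroxy-5-[(3-methylbutyl)amino]-3-{(2E)-5-[(1R,3R)-1,3-dimethyl-2-methylidenecyclohexyl]-3-methylpent-2-en-1-yl}cyclohexa-2,5-diene-1,4-dione | C=C1[C@H](C)CCC[C@]1(C)CC/C(C)=C/CC1=C(O)C(=O)C=C(NCCC(C)C)C1=O | target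

**Total step count:** 14
**Longest linear sequence:** 11 steps (steps 1–4, then 8–14)

**Steps most likely to fail**

Step 11 (key step). The hydroboration may not discriminate fully between the vinyl group and the 1,1-disubstituted alkene. Oxidative addition at the β-branched bromide may be slow, so that β-hydride elimination toward the conjugated diene or intermolecular coupling competes with ring closure. The fallback sets out from 17 and comes back at 19; it forms the same C4–C5 bond by a sulfone-carbanion 6-exo-tet alkylation. Compound 17 is treated with PhSO2Na (DMF, 60 °C) to give the phenyl sulfone F1. The vinyl group of F1 is hydroborated with the more discriminating Sia2BH and oxidised (NaBO3·4H2O) to the primary alcohol F2. This is converted (I2, PPh3, imidazole) into the primary iodide F3. Lithium diisopropylamide (THF, −78 → 0 °C, high dilution) should close the ring to the cyclic sulfone F4, a mixture at C4. Reductive desulfonylation with Na(Hg) and Na2HPO4 in MeOH then removes the sulfonyl group and should give 19.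

Step 8. The hydroalumination may give some of the terminal alkenylalane. Transfer of the hindered, α-branched alkenyl group to the fully substituted γ-carbon may be slow, so that isobutyl transfer or direct SN2 attack competes, and facial control at the new quaternary carbon may be incomplete. The fallback sets out from 13 (via 14) and comes back at 15; it moves the union into the boron manifold. The alkenylalane 14 is trapped with 2-methoxy-4,4,5,5-tetramethyl-1,3,2-dioxaborolane to give the isolable alkenylboronic ester F5, which can be freed from regioisomers. F5 is then coupled with 9 under CuCl (5 mol %), L* and NaOMe in THF at rt, an NHC–copper allylic substitution of alkenyl–B(pin) reagents that tolerates hindered 1,1-disubstituted alkenyl groups and should give 15. Because C3 is fixed, any C1 epimer is a diastereomer and can be removed by chromatography.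

Step 13. Hydroxide may attack the other vinylogous ester (C5), methoxide exchange may scramble the positions, or the quinone may degrade in base. The fallback sets out from 20 and comes back at 23; it reverses the order of the two substitutions. Compound 20 is treated with 22 (1.1 equiv, EtOH, 0 °C), and aminolysis of the less hindered C5 methoxy group should give the 5-(isopentylamino)-2-methoxyquinone F6. Hydrolysis of the one remaining, alkyl-flanked vinylogous ester (KOH, MeOH/H2O; then 1 M HCl) should then give 23.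

**Further compounds**
F1 | step 11 | (2S,4S,7E)-4-ethenyl-2,4,7-trimethyl-3-methylidene-1-(phenylsulfonyl)-9-(2,3,5,6-tetramethoxyphenyl)non-7-ene | C=C[C@](C(=C)[C@H](C)CS(=O)(=O)c1ccccc1)(C)CC/C(C)=C/Cc1c(OC)c(OC)cc(OC)c1OC
F2 | step 11 | primary alcohol from hydroboration–oxidation of the ethenyl group of F1 | OCC[C@](C(=C)[C@H](C)CS(=O)(=O)c1ccccc1)(C)CC/C(C)=C/Cc1c(OC)c(OC)cc(OC)c1OC
F3 | step 11 | primary iodide corresponding to F2 | ICC[C@](C(=C)[C@H](C)CS(=O)(=O)c1ccccc1)(C)CC/C(C)=C/Cc1c(OC)c(OC)cc(OC)c1OC
F4 | step 11 | 4-(phenylsulfonyl) derivative of 19 (cyclic sulfone, mixture at C4) | C=C1[C@H](C)C(S(=O)(=O)c2ccccc2)CC[C@]1(C)CC/C(C)=C/Cc1c(OC)c(OC)cc(OC)c1OC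
F5 | step 8 | tert-butyldimethyl{[(2S)-2-methyl-3-(4,4,5,5-tetramethyl-1,3,2-dioxaborolan-2-yl)but-3-en-1-yl]oxy}silane | C=C(B1OC(C)(C)C(C)(C)O1)[C@H](C)CO[Si](C)(C)C(C)(C)C
F6 | step 13 | 2-methoxy-5-[(3-methylbutyl)amino]-3-{(2E)-5-[(1R,3R)-1,3-dimethyl-2-methylidenecyclohexyl]-3-methylpent-2-en-1-yl}cyclohexa-2,5-diene-1,4-dione | C=C1[C@H](C)CCC[C@]1(C)CC/C(C)=C/CC1=C(OC)C(=O)C=C(NCCC(C)C)C1=O
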